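**Plan**
- Retrosynthesis: the O5–benzyl bond of a protected precursor is cut first, then the C2–C3 bond between the acetoxy-bearing carbon and the arylethyl unit, then the C3–Br and C3–OAc bonds back to an aldehyde C=O and acetyl bromide.
- Enabling feature (chain numbered from the benzylic carbon C1; the only ring is the untouched benzene ring): C3 is a dialkyl carbinol carbon that carries its own acetate, so it can be made as the carbon of a 1-bromoalkyl acetate and turned into an alpha-acetoxy radical that bonds to C2.
- Forward: the C3–C10 piece is built from methyl 3-oxooctanoate (hydrogenation, O-benzylation, reduction to the aldehyde, acetyl bromide addition). The C1–C2 arylethyl piece is zincated, the two are joined at C2–C3 by nickel catalysis, and hydrogenolysis ends the route. No ring is formed.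
- Stereochemistry: C5 (S) comes from (S)-BINAP–ruthenium hydrogenation of the beta-keto ester. C3 (S, 1,3-anti to C5) comes from the chiral bis(oxazoline)–nickel catalyst in the stereoconvergent coupling.

Key step: step 6

Remark: L* is 2,2'-(propane-2,2-diyl)bis(4-phenyl-4,5-dihydro-1,3-oxazole), available as (S,S) and (R,R); its sense of induction is assumed to carry over from simple 1-bromoalkyl acetates, and the antipode that delivers the 3S acetate is the one used.

**Step 1**
Reactants: 1 methyl 3-oxooctanoate
Product: 2 methyl (3S)-3-hydroxyoctanoate
Conditions: H2 (4 atm), RuCl2[(S)-BINAP] (0.1 mol %), MeOH, 100 °C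
Reagents that add atoms: none
Why: Noyori asymmetric hydrogenation of a beta-keto ester, in which the ester carbonyl chelates ruthenium and the (S)-BINAP ligand directs hydride to the ketone face that gives the 3S carbinol, the future C5 of the target.

**Step 2**
Reactants: 2 methyl (3S)-3-hydroxyoctanoate
Product: 3 methyl (3S)-3-(benzyloxy)octanoate
Conditions: BnOC(=NH)CCl3 (1.5 equiv), TfOH (5 mol %), cyclohexane/CH2Cl2, 0 °C to rt
Reagents that add atoms: benzyl 2,2,2-trichloroacetimidate, N=C(OCc1ccccc1)C(Cl)(Cl)Cl
Why: acid-catalysed O-benzylation with the trichloroacetimidate avoids the alkoxide that would trigger retro-aldol or elimination in a beta-hydroxy ester, and the stereocentre is not touched because only the O–H bond reacts.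

**Step 3**
Reactants: 3 methyl (3S)-3-(benzyloxy)octanoate
Product: 5 (3S)-3-(benzyloxy)octanal, via aluminium hemiacetal 4 (not isolated)
Conditions: i-Bu2AlH (1.1 equiv), CH2Cl2, −78 °C; MeOH quench, aq. Rochelle salt
Reagents that add atoms: none
Why: partial ester reduction with i-Bu2AlH at low temperature should stop at the tetrahedral aluminium hemiacetal, which is stabilised by chelation to the beta-benzyloxy oxygen and releases the aldehyde only on aqueous work-up.

**Step 4**
Reactants: 5 (3S)-3-(benzyloxy)octanal; 6 acetyl bromide
Product: 7 (1RS,3S)-3-(benzyloxy)-1-bromooctyl acetate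
Conditions: AcBr (1.05 equiv), ZnBr2 (1 mol %), CH2Cl2, −20 to 0 °C; volatiles removed in vacuo, used crude
Reagents that add atoms: none
Why: acyl bromides add across an aldehyde C=O to give 1-bromoalkyl esters (O-acylation, then bromide capture of the acyloxycarbenium ion); the new C1 centre forms as both epimers, which is harmless because it becomes planar in step 6, and the cold, near-stoichiometric conditions should spare the benzyl ether.

**Step 5**
Reactants: 8 4-(2-bromoethyl)-1,2-dimethoxybenzene
Product: 9 [2-(3,4-dimethoxyphenyl)ethyl]zinc bromide
Conditions: Zn dust (1.5 equiv), I2 (5 mol %), DMA, 70 °C; titrated, used as solution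
Reagents that add atoms: zinc, [Zn]
Why: direct insertion of iodine-activated zinc into a primary alkyl bromide in a polar amide solvent is a standard route to alkylzinc bromides, and the dimethoxyarene is inert to it.

**Step 6**
Reactants: 7 (1RS,3S)-3-(benzyloxy)-1-bromooctyl acetate; 9 [2-(3,4-dimethoxyphenyl)ethyl]zinc bromide
Product: 10 (3S,5S)-5-(benzyloxy)-1-(3,4-dimethoxyphenyl)decan-3-yl acetate
Conditions: NiBr2·MeOCH2CH2OMe (10 mol %), L* (12 mol %), 9 (1.6 equiv), THF/DMA, 0 °C
Reagents that add atoms: none
Why: Monovalent nickel abstracts bromine from either C1 epimer of 7 to give one planar alpha-acetoxy radical at the future C3, while the arylethyl group of 9 is transferred to divalent nickel; capture of the radical gives a trivalent dialkylnickel that reductively eliminates the C2–C3 bond and returns monovalent nickel. The closest known reaction type is the nickel/bis(oxazoline)-catalysed enantioconvergent alkyl–alkyl (Negishi-type) coupling of racemic 1-bromoalkyl esters with alkylzinc nucleophiles, applied here to an electrophile that carries an additional remote stereocentre. No ring is closed. The new C3 stereocentre is set by the chiral ligand on nickel, with the acetate carbonyl acting as the coordinating group that orients the radical, so the 3S (1,3-anti) acetate is expected under catalyst control and the C5 benzyloxy centre should only modulate the ratio. The step needs facial selectivity at C3 and chemoselectivity for cross-coupling over loss of HBr to the enol acetate; the ether oxygen sits on C5 and not next to the radical, so no beta-alkoxy elimination is possible, and the C3 epimer, being a diastereomer, can be removed by chromatography.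

**Step 7**
Reactants: 10 (3S,5S)-5-(benzyloxy)-1-(3,4-dimethoxyphenyl)decan-3-yl acetate
Product: 11 (3S,5S)-1-(3,4-dimethoxyphenyl)-5-hydroxydecan-3-yl acetate
Conditions: H2 (1 atm), Pd/C (10 wt % Pd, 10 mol %), EtOAc, rt
Reagents that add atoms: none
Why: heterogeneous hydrogenolysis of the benzyl ether in a neutral, aprotic solvent should free the C5 hydroxyl without the acid or base that would drive 1,3-acetyl migration or transesterification, and neither stereocentre is involved.

**Compound list**
1 | methyl 3-oxooctanoate | CCCCCC(=O)CC(=O)OC | starting material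
2 | methyl (3S)-3-hydroxyoctanoate | CCCCC[C@H](O)CC(=O)OC | intermediate
3 | methyl (3S)-3-(benzyloxy)octanoate | CCCCC[C@H](OCc1ccccc1)CC(=O)OC | intermediate
4 | diisobutylaluminium (3S)-3-(benzyloxy)-1-methoxyoctan-1-olate (aluminium hemiacetal, both C1 epimers) | CCCCC[C@H](OCc1ccccc1)CC(OC)O[Al](CC(C)C)CC(C)C | intermediate
5 | (3S)-3-(benzyloxy)octanal | CCCCC[C@H](OCc1ccccc1)CC=O | intermediate
6 | acetyl bromide | CC(=O)Br | starting material
7 | (1RS,3S)-3-(benzyloxy)-1-bromooctyl acetate | CCCCC[C@H](OCc1ccccc1)CC(Br)OC(C)=O | intermediate
8 | 4-(2-bromoethyl)-1,2-dimethoxybenzene | COc1ccc(CCBr)cc1OC | starting material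
9 | [2-(3,4-dimethoxyphenyl)ethyl]zinc bromide | COc1ccc(CC[Zn]Br)cc1OC | intermediate
10 | (3S,5S)-5-(benzyloxy)-1-(3,4-dimethoxyphenyl)decan-3-yl acetate | CCCCC[C@H](OCc1ccccc1)C[C@H](CCc1ccc(OC)c(OC)c1)OC(C)=O | intermediate
11 | (3S,5S)-1-(3,4-dimethoxyphenyl)-5-hydroxydecan-3-yl acetate | CCCCC[C@H](O)C[C@H](CCc1ccc(OC)c(OC)c1)OC(C)=O | target

**Step count**
Total steps: 7. Longest linear sequence: 6 (steps 1, 2, 3, 4, 6, 7); step 5 is the side branch.

**Steps most likely to fail**

Step 6. The catalyst and the C5 centre may be mismatched and give poor facial selectivity at C3. The alpha-acetoxy radical may also translocate by a 1,5-hydrogen shift from the benzylic CH2 of the ether, and the bromo acetate may lose HBr or hydrolyse before it couples. The fallback makes the same C2–C3 bond by polar addition and sets out from 8 and 5. Bromide 8 is converted (Mg, THF) into [2-(3,4-dimethoxyphenyl)ethyl]magnesium bromide F1. F1 is added to aldehyde 5 at −78 °C, where precomplexation with MgBr2·OEt2 should favour the 1,3-anti epimer through a six-membered chelate. The products are (3S,5S)-5-(benzyloxy)-1-(3,4-dimethoxyphenyl)decan-3-ol F2 and its epimer (3R,5S)-5-(benzyloxy)-1-(3,4-dimethoxyphenyl)decan-3-ol F3, which are separated by chromatography. F2 is acetylated with retention (Ac2O, pyridine, DMAP) and F3 with inversion (AcOH, PPh3, DIAD, Mitsunobu reaction), so both return to the route at 10.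

Step 4. Acetyl bromide or adventitious HBr may cleave the benzyl ether, or acid may promote loss of benzyl alcohol from the beta-alkoxy aldehyde. The fallback avoids the acyl bromide and sets out from 5. The aldehyde is converted with Ac2O and catalytic I2 into (3S)-3-(benzyloxy)octane-1,1-diyl diacetate F4. One acetoxy group is then exchanged for bromide with Me3SiBr (CH2Cl2, 0 °C), in the way anomeric acetates of benzylated sugars are turned into glycosyl bromides. This returns to the route at 7.

Step 3. The reduction may run past the aldehyde stage, or benzyl alcohol may be lost by beta-elimination during the aluminium work-up. The fallback sets out from 3, which is reduced fully with LiAlH4 (THF, 0 °C) to (3S)-3-(benzyloxy)octan-1-ol F5. F5 is oxidised under buffered, non-basic conditions (Dess–Martin periodinane, NaHCO3, CH2Cl2) and returns to the route at 5.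

**Further compounds**
F1 | step 6 | [2-(3,4-dimethoxyphenyl)ethyl]magnesium bromide | COc1ccc(CC[Mg]Br)cc1OC
F2 | step 6 | (3S,5S)-5-(benzyloxy)-1-(3,4-dimethoxyphenyl)decan-3-ol | CCCCC[C@H](OCc1ccccc1)C[C@H](CCc1ccc(OC)c(OC)c1)O
F3 | step 6 | (3R,5S)-5-(benzyloxy)-1-(3,4-dimethoxyphenyl)decan-3-ol | CCCCC[C@H](OCc1ccccc1)C[C@@H](CCc1ccc(OC)c(OC)c1)O
F4 | step 4 | (3S)-3-(benzyloxy)octane-1,1-diyl diacetate | CCCCC[C@H](OCc1ccccc1)CC(OC(C)=O)OC(C)=O
F5 | step 3 | (3S)-3-(benzyloxy)octan-1-ol | CCCCC[C@H](OCc1ccccc1)CCO
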